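Watch the first minute.

    substrate + reagent ⇌ target (K1 = 330 L mol⁻¹, k1 = 34 L mol⁻¹ s⁻¹)
    reagent → decomposition product (k2 = 4.7 × 10⁻⁵ s⁻¹)

substrate 10 mM; reagent 5.00 mM; time 10 min

- the reaction counts as stopped when no species that holds the substrate changes by six tenths of a point or more over the second half of the time
- run time (flask): 10 min

- why nothing more happens at 10 min, or that something still does (forward and back rates have come level / it is still moving / all of the substrate has reacted / the reagent has run out first)
- part of the substrate gone at 10 min
- the target standing at 10 min, as a percentage of the substrate charged

In the flask, substrate and reagent start at a forward rate of 1.70 mM s⁻¹, and at that pace the reagent charge lasts 2.94 s, far shorter than the run. Two factors then slow the forward rate: the free part of the reagent and the free part of the substrate. Let y be the part of the reagent charge standing as target, and let H be the binding number, the equilibrium constant of step 1 times the substrate charged, 3.30. The back rate, as a fraction of the starting forward rate, is y/H, so the rates come level when the product of the two factors equals y/H.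

Solved by hand for the flask, this balance gives y = 0.685. The reagent factor is then 0.315, the substrate factor is 0.658, and the forward rate has dropped to 0.352 mM s⁻¹. The balance puts target at 34.2 % of the substrate charged, below the 50.0 % allowed by reagent, the limiting reagent. Step 2 is a small correction, its half-life of 4.1 h being far longer than the run. It takes 0.0445 mM of reagent over the run, and the second half's share, even taken wholly from target, is 0.22 percentage points.

The forecast's answer for the end is "forward and back rates have come level", with 34 % of the substrate gone and 34 % standing as target, and its words are “the forward and back rates are level long before 10 min”. The simulation of the flask answers "forward and back rates have come level", with 34.0 % of the substrate gone and 34.0 % standing as target; target already reads 34.2 % at 1.00 min.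

At 10.0 min the flask's two factors multiply to 0.206, and y/H from its target reading is 0.206. The neighbour flask with 17 mM of substrate has a binding number of 5.61. The same balance gives y = 0.810, so the product of its two factors should come to 0.144. The neighbour's simulated factors, 19 % for reagent and 76 % for substrate, multiply to 0.144, and its target stands at 23.7 % of its larger substrate charge.

The constants were chosen freely; the flask was simulated.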